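The readings stem from a simulated flask from invented constants, and the scatter is random.

Start with the easy step: in its first hours a flask gains intermediate A along a straight line, and that slope can be read as a fraction of the charge per hour.

| setting | south | north | blue | red | ochre |
|---|---|---|---|---|---|
| substrate | 0.27 M | 0.60 M | 0.40 M | 0.40 M | 0.40 M |
| temperature | 45 °C | 78 °C | 30 °C | 90 °C | 60 °C |
| remark | run made earlier | run made earlier |  |  |  |
| time |  |  | 30 h | 30 h | 30 h |

| run | time / h | intermediate A / % | target / % |
|---|---|---|---|
| south | 1.00 | 0.3 | 1.5 |
| south | 3.00 | 1.0 | 0 |
| south | 5.00 | 0.6 | 1.0 |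
| south | 8.00 | 1.3 | 1.1 |
| south | 10.0 | 0 | 0 |
| south | 15.0 | 0.8 | 0.6 |
| south | 20.0 | 1.3 | 0.7 |
| north | 0.500 | 2.3 | 0 |
| north | 1.00 | 5.5 | 0 |
| north | 1.33 | 5.0 | 1.4 |
| north | 2.00 | 9.3 | 0.4 |
| north | 2.50 | 11.6 | 1.1 |
| north | 3.00 | 12.8 | 0 |
| north | 4.00 | 13.9 | 0 |

(scatter of a reading: 1 percentage point)

- which flask leads in amount of intermediate A, in percent of the substrate charged ("all alike" within 1.5 percentage points) (blue / red / ochre / all alike)
- how much intermediate A is there at the end, in percent of the substrate charged: blue
- how much intermediate A is there at the end, in percent of the substrate charged: red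
- how much intermediate A is there at the end, in percent of the substrate charged: ochre

**First instants.** The south run's last reading gives 6.50 × 10⁻⁴ /h and the north run's reading at 2.00 h gives 0.0465 /h. I treat these fractions as comparable although the charges differ, and that puts a loose 120 kJ/mol on the making of A. Blue then stays in its straight line and reaches 0.206%.

**Middle.** The north curve bends, and ochre's 30 h corresponds to 3.24 h of the north run, which falls between its last two readings. My figure for ochre is therefore 13.3%.

**End.** Red corresponds to 117 h of the north run, far past the last north reading, so the small loss of A becomes the question. North's target readings reach 1.4% at their highest and end at 0%, so I take one scatter, 1 percentage point, as the size of the target formed, while the area under north's A curve is about 0.278 h. Dividing gives 0.0360 /h. Scaled to red, this is the assumed leak 0.140 /h: a first-order loss of A, supposing that A goes straight to target and that north formed about one scatter of target. This is a working size, not a bound. At that leak, north's last reading shrinks to 0.207% over red's 30 h, but a smaller leak leaves red higher, and without any leak north's last reading of 13.9% stands above my ochre figure. I put ochre ahead of red as a judgement that rests on the assumed leak.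

The forecast chose red, with 0.2%, 15% and 11% for blue, red and ochre, red being a flask that “reaches the plateau quickly, then possibly leaks slowly to target”.

    intermediate B → target (k = 0.160 /h, Ea = 122 kJ/mol)
    2 substrate → self-condensation product (k = 0.570 /M/h, Ea = 88.0 kJ/mol)
    substrate → intermediate A (k = 0.270 /h, Ea = 123 kJ/mol)
    intermediate A → intermediate B (k = 0.150 /h, Ea = 125 kJ/mol)
    (constants at 90 °C)

Ochre leads with 12.5%, against 0.249% in blue and 1.21% in red. At red's end, A is made at hardly any of the rate at which it is used, 0.0168. Red holds 10.3% at 15.0 h, and 0.140 /h takes that to 1.26% by the end, against 1.21%. Red read at 8.0 h holds 23.6%; the same rate gives 13.5% at 12 h, and red read then holds 15.1%.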